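**Plan**

- Retrosynthesis: first the two O–methyl bonds that mask the ring A hydroquinone, then the C3'–Br, C5'–Br and C6'–Br bonds of ring B, traced back to two C–Si bonds and one C–H bond.
- Ring B is then opened at C1'–C2', C3'–C4' and C4'–C5' into a chromium carbene complex, trimethylsilylacetylene (C2', C3') and one CO ligand (C4'). The carbene carbon C1' already holds the ring A oxygen and a 1-silylvinyl group (C6', C5').
- The C1'–O bond is cut last, giving an acyl chromate and 2,4-dibromo-3,6-dimethoxyphenol, itself two C–Br bonds away from 2,5-dimethoxyphenol.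
- Forward: ring A is bought and dibrominated, its oxygen is transferred to the carbene carbon, ring B (the only ring made) closes by benzannulation, bromine replaces both silyl groups and one hydrogen, and BBr3 unmasks the hydroquinone.
- Enabling feature: ring B (C1'–OAr, C2'–H, C3'–Br, C4'–OH, C5'–Br, C6'–Br) is a 4-aryloxyphenol, the oxygen pattern a carbene benzannulation delivers, and its C3' and C6' bromines sit where the two building blocks can carry silicon.
- Stereochemistry: the target has no stereocentre and no configurationally stable axis, so nothing has to be controlled.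

Key step: step 4

Assumption: ring A is numbered C1–C6 (ether oxygen on C6, hydroxyls on C1 and C4) and ring B C1'–C6' (ether oxygen on C1', hydroxyl on C4'); 2,5-dimethoxyphenol is taken as a catalogue compound.

**Route**

Step 1
Reactants: 1 2,5-dimethoxyphenol
Product: 2 2,4-dibromo-3,6-dimethoxyphenol
Conditions: Br2 (2.05 equiv), CH2Cl2, 0 °C to rt; aq. Na2S2O3 wash
Reagents that add atoms: bromine, BrBr
Why: Electrophilic aromatic bromination in which the hydroxyl sends bromine to its para and ortho carbons (each also ortho to the 5-methoxy group), while the third free carbon, activated by one methoxy group only, should stay untouched at two equivalents.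

Step 2
Reactants: 3 (1-bromovinyl)trimethylsilane; 4 chromium hexacarbonyl, Cr(CO)6
Product: 7 tetramethylammonium pentacarbonyl[2-(trimethylsilyl)prop-2-enoyl]chromate, via 1-(trimethylsilyl)vinyllithium 5 (not isolated), via lithium acylchromate 6 (not isolated)
Conditions: t-BuLi (2.0 equiv), Et2O, −78 °C; Cr(CO)6, −78 °C to rt; Me4NBr, H2O, rt
Reagents that add atoms: tetramethylammonium bromide, C[N+](C)(C)C.[Br-]
Why: Bromine–lithium exchange followed by the Fischer addition of an organolithium to a CO ligand of Cr(CO)6 gives the acyl chromate, and cation exchange should deliver it as a storable ammonium salt.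

Step 3
Reactants: 7 tetramethylammonium pentacarbonyl[2-(trimethylsilyl)prop-2-enoyl]chromate; 2 2,4-dibromo-3,6-dimethoxyphenol
Product: 9 pentacarbonyl[(2,4-dibromo-3,6-dimethoxyphenoxy)(1-trimethylsilylethenyl)carbene]chromium, via acetoxycarbene complex 8 (not isolated)
Conditions: AcBr (1.05 equiv), CH2Cl2, −40 °C; then 2 (1.1 equiv), −40 °C to 0 °C; fast filtration through SiO2 under Ar
Reagents that add atoms: none
Why: O-acylation of the acyl chromate gives an acetoxycarbene complex whose electrophilic carbene carbon should undergo addition–elimination with the phenol (acyloxy-to-aryloxy exchange of Fischer carbene complexes), the standard entry to aryloxycarbene complexes.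

Step 4
Reactants: 9 pentacarbonyl[(2,4-dibromo-3,6-dimethoxyphenoxy)(1-trimethylsilylethenyl)carbene]chromium; 10 trimethylsilylacetylene
Product: 12 4-(2,4-dibromo-3,6-dimethoxyphenoxy)-2,5-bis(trimethylsilyl)phenol, via tricarbonylchromium arene complex 11 (not isolated)
Conditions: HC≡CSiMe3 (3 equiv), THF (0.05 M), 50 °C, sealed tube, Ar; then air, Et2O, rt; Et3N-washed SiO2
Reagents that add atoms: none
Why: Proposed new method: loss of one cis CO from 9 lets the alkyne coordinate and insert into the Cr=C bond, CO insertion then gives a chromium-bound dienylketene, and 6π electrocyclisation onto the vinyl CH2 followed by enolisation gives the phenol as its Cr(CO)3 complex 11, which air strips to 12. The closest known reaction type is the Dötz benzannulation of alkenyl(alkoxy)carbene complexes of chromium, and of their aryloxy analogues, with alkynes to give 4-alkoxy- or 4-aryloxyphenols; untested is the combination of a 1-silylvinyl group, a doubly ortho-substituted aryloxy group and a silylalkyne. Ring B closes by that 6π electrocyclisation of the dienylketene (C4' onto C5'), after C1'–C2' is made by alkyne insertion and C3'–C4' by CO insertion, a formal [3+2+1] assembly. No stereocentre is created. The step needs the alkyne to insert with its CH carbon on the carbene carbon C1' and its silylated carbon next to the incoming CO, which the usual steric bias of terminal alkynes should secure, and it needs six-ring closure with CO uptake rather than cyclopentannulation, which an alkenyl carbene on chromium in THF favours. Trimethylsilyl, not a bulkier silyl group, is chosen so that the silyl-substituted ketene cyclises instead of persisting, the weakly donating aryloxy group should let CO leave near 50 °C, and (NH4)2Ce(NO3)6 is kept out of the work-up because it would oxidise the 4-aryloxyphenol to a quinone.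

Step 5
Reactants: 12 4-(2,4-dibromo-3,6-dimethoxyphenoxy)-2,5-bis(trimethylsilyl)phenol
Product: 13 2,3,6-tribromo-4-(2,4-dibromo-3,6-dimethoxyphenoxy)phenol
Conditions: NBS (2.05 equiv), CH2Cl2/MeCN, −20 °C to 0 °C; then Br2 (1.05 equiv), 0 °C to rt; aq. Na2S2O3
Reagents that add atoms: N-bromosuccinimide, O=C1CCC(=O)N1Br; bromine, BrBr
Why: Electrophilic aromatic bromination combined with ipso-bromodesilylation of arylsilanes: NBS should brominate the two carbons flanking the hydroxyl (C5'–H and silylated C3') without releasing HBr, so the C6' silyl marker survives until Br2 replaces it at the silicon-bearing carbon, where β-silyl stabilisation of the arenium ion should outpace attack at C2'–H or at the deactivated C2–H of ring A.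

Step 6
Reactants: 13 2,3,6-tribromo-4-(2,4-dibromo-3,6-dimethoxyphenoxy)phenol
Product: 14 3,5-dibromo-2-(2,3,5-tribromo-4-hydroxyphenoxy)benzene-1,4-diol (CNP0084224.0)
Conditions: BBr3 (5 equiv), CH2Cl2, −78 °C to rt; MeOH then H2O; aq. Na2S2O4 wash under Ar
Reagents that add atoms: none
Why: Lewis-acid ether cleavage in which BBr3 coordinates each methoxy oxygen and bromide removes the methyl group by SN2, while the diaryl ether and the aryl bromides are inert and the reducing work-up should protect the air-sensitive hydroquinone.

**Compound list**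

1 | 2,5-dimethoxyphenol | COc1ccc(OC)c(O)c1 | starting material
2 | 2,4-dibromo-3,6-dimethoxyphenol | Oc1c(OC)cc(Br)c(OC)c1Br | intermediate
3 | (1-bromovinyl)trimethylsilane | C=C(Br)[Si](C)(C)C | starting material
4 | chromium hexacarbonyl, Cr(CO)6 | O=C=[Cr](=C=O)(=C=O)(=C=O)(=C=O)=C=O | starting material
5 | 1-(trimethylsilyl)vinyllithium (not isolated) | [Li]C(=C)[Si](C)(C)C | intermediate
6 | lithium pentacarbonyl[2-(trimethylsilyl)prop-2-enoyl]chromate (not isolated) | [Li+].O=C=[Cr](=C=O)(=C=O)(=C=O)(=C=O)=C([O-])C(=C)[Si](C)(C)C | intermediate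
7 | tetramethylammonium pentacarbonyl[2-(trimethylsilyl)prop-2-enoyl]chromate | C[N+](C)(C)C.O=C=[Cr](=C=O)(=C=O)(=C=O)(=C=O)=C([O-])C(=C)[Si](C)(C)C | intermediate
8 | pentacarbonyl[acetoxy(1-trimethylsilylethenyl)carbene]chromium (not isolated) | O=C=[Cr](=C=O)(=C=O)(=C=O)(=C=O)=C(OC(C)=O)C(=C)[Si](C)(C)C | intermediate
9 | pentacarbonyl[(2,4-dibromo-3,6-dimethoxyphenoxy)(1-trimethylsilylethenyl)carbene]chromium | O=C=[Cr](=C=O)(=C=O)(=C=O)(=C=O)=C(Oc1c(OC)cc(Br)c(OC)c1Br)C(=C)[Si](C)(C)C | intermediate
10 | trimethylsilylacetylene | C#C[Si](C)(C)C | starting material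
11 | tricarbonyl[η6-4-(2,4-dibromo-3,6-dimethoxyphenoxy)-2,5-bis(trimethylsilyl)phenol]chromium, Cr(CO)3 bound to ring B and written as a separate fragment (not isolated) | Oc1cc([Si](C)(C)C)c(Oc2c(OC)cc(Br)c(OC)c2Br)cc1[Si](C)(C)C.O=C=[Cr](=C=O)=C=O | intermediate
12 | 4-(2,4-dibromo-3,6-dimethoxyphenoxy)-2,5-bis(trimethylsilyl)phenol | Oc1cc([Si](C)(C)C)c(Oc2c(OC)cc(Br)c(OC)c2Br)cc1[Si](C)(C)C | intermediate
13 | 2,3,6-tribromo-4-(2,4-dibromo-3,6-dimethoxyphenoxy)phenol | Oc1c(Br)cc(Oc2c(OC)cc(Br)c(OC)c2Br)c(Br)c1Br | intermediate
14 | 3,5-dibromo-2-(2,3,5-tribromo-4-hydroxyphenoxy)benzene-1,4-diol | Oc1cc(Br)c(O)c(Br)c1Oc1cc(Br)c(O)c(Br)c1Br | target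

**Count**

Total steps: 6. Longest linear sequence: 5 steps (3 → 7 → 9 → 12 → 13 → 14; the branch from 1 through 2 is equally long).

**Steps most likely to fail**

Step 4. The alkyne may insert with the reverse orientation, the silyl-substituted dienylketene may stall or close to a five-membered ring without taking up CO, or the labile aryloxycarbene may decompose before CO is lost. The fallback uses known chemistry only, sets out from 2 and comes back at 13, leaving the chromium chemistry aside. Nucleophilic aromatic substitution of 2 on 2-bromo-1-fluoro-4-nitrobenzene (K2CO3, DMF, 80 °C) would give 2-bromo-1-(2,4-dibromo-3,6-dimethoxyphenoxy)-4-nitrobenzene F1, in which the C6' bromine is already in place. Reduction with Fe and NH4Cl in aqueous EtOH would give 3-bromo-4-(2,4-dibromo-3,6-dimethoxyphenoxy)aniline F2. NBS (2 equiv, MeCN, 0 °C) would brominate both carbons ortho to the amino group to give 2,3,6-tribromo-4-(2,4-dibromo-3,6-dimethoxyphenoxy)aniline F3. Diazotisation (NaNO2, H2SO4, AcOH, 0 °C) to 2,3,6-tribromo-4-(2,4-dibromo-3,6-dimethoxyphenoxy)benzenediazonium hydrogensulfate F4 and hydroxydediazoniation with Cu2O and Cu(NO3)2 in water would give 13.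

Step 5. The C6' silyl marker may be lost by protodesilylation before bromine replaces it, ipso attack para to the hydroxyl may oxidise the 4-aryloxyphenol to a quinone with loss of ring A, or bromination may run on to C2' or to C2 of ring A. The fallback sets out from 12 and comes back at 13 with the phenol masked during silicon–bromine exchange. Ac2O and pyridine would give 4-(2,4-dibromo-3,6-dimethoxyphenoxy)-2,5-bis(trimethylsilyl)phenyl acetate F5. Br2 (2.1 equiv, CH2Cl2, 0 °C to rt) would then replace only the two silyl groups, with no C–H bromination and hence no HBr, to give 2,5-dibromo-4-(2,4-dibromo-3,6-dimethoxyphenoxy)phenyl acetate F6. K2CO3 in MeOH would free 2,5-dibromo-4-(2,4-dibromo-3,6-dimethoxyphenoxy)phenol F7, and NBS (1 equiv) would brominate its single free carbon ortho to the hydroxyl (C5') to give 13.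

Step 3. Addition of the hindered, electron-poor phenol to the carbene carbon may be slower than thermal decay of the acetoxycarbene complex, or the acetyl group may be transferred to the phenol instead. The fallback sets out from 2 and 7 and comes back at 9, replacing neutral alcoholysis by an anionic addition–elimination on a shielded acyloxy complex. NaH in THF would turn 2 into sodium 2,4-dibromo-3,6-dimethoxyphenoxide F8. Pivaloyl chloride (CH2Cl2, −40 °C) would turn 7 into pivaloyloxycarbene complex pentacarbonyl[(2,2-dimethylpropanoyloxy)(1-trimethylsilylethenyl)carbene]chromium F9, whose tert-butyl group blocks attack at the acyl carbon. The phenoxide should then add to the carbene carbon and expel pivalate to give 9.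

**Further compounds**

F1 | step 4 | 2-bromo-1-(2,4-dibromo-3,6-dimethoxyphenoxy)-4-nitrobenzene | O=[N+]([O-])c1ccc(Oc2c(OC)cc(Br)c(OC)c2Br)c(Br)c1
F2 | step 4 | 3-bromo-4-(2,4-dibromo-3,6-dimethoxyphenoxy)aniline | Nc1ccc(Oc2c(OC)cc(Br)c(OC)c2Br)c(Br)c1
F3 | step 4 | 2,3,6-tribromo-4-(2,4-dibromo-3,6-dimethoxyphenoxy)aniline | Nc1c(Br)cc(Oc2c(OC)cc(Br)c(OC)c2Br)c(Br)c1Br
F4 | step 4 | 2,3,6-tribromo-4-(2,4-dibromo-3,6-dimethoxyphenoxy)benzenediazonium hydrogensulfate | N#[N+]c1c(Br)cc(Oc2c(OC)cc(Br)c(OC)c2Br)c(Br)c1Br.OS(=O)(=O)[O-]
F5 | step 5 | 4-(2,4-dibromo-3,6-dimethoxyphenoxy)-2,5-bis(trimethylsilyl)phenyl acetate | CC(=O)Oc1cc([Si](C)(C)C)c(Oc2c(OC)cc(Br)c(OC)c2Br)cc1[Si](C)(C)C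
F6 | step 5 | 2,5-dibromo-4-(2,4-dibromo-3,6-dimethoxyphenoxy)phenyl acetate | CC(=O)Oc1cc(Br)c(Oc2c(OC)cc(Br)c(OC)c2Br)cc1Br
F7 | step 5 | 2,5-dibromo-4-(2,4-dibromo-3,6-dimethoxyphenoxy)phenol | Oc1cc(Br)c(Oc2c(OC)cc(Br)c(OC)c2Br)cc1Br
F8 | step 3 | sodium 2,4-dibromo-3,6-dimethoxyphenoxide | [Na+].[O-]c1c(OC)cc(Br)c(OC)c1Br
F9 | step 3 | pentacarbonyl[(2,2-dimethylpropanoyloxy)(1-trimethylsilylethenyl)carbene]chromium | O=C=[Cr](=C=O)(=C=O)(=C=O)(=C=O)=C(OC(=O)C(C)(C)C)C(=C)[Si](C)(C)C
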